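(The data stem from a simulated flask for an exercise; the scatter is artificial.)

The beta run, charged with 1.4 equiv of X, shows Z, as a part of the Q charged, falling from 26% at 1.50 min to 3% at 20.0 min. The decision on Thursday's flask hangs on that fall: whether its 40 min should stand, if Z is to be read at the end.

common to all: Q 0.80 M (in portions, 4)
- beta: X 1.4 equiv; run made earlier; portions every 12 s
- Thursday's: X 1.20 equiv; the portions of Q follow each other after 12 s, the first at the start; time 40 min
- Wednesday's: X 3.00 equiv; the portions of Q follow each other after 12 s, the first at the start; time 40 min

beta run (percent of the Q charged)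

| time / min | Z / % | J / % |
|---|---|---|
| 1.50 | 26 | 3 |
| 2.50 | 17 | 4 |
| 4.00 | 10 | 0 |
| 6.00 | 4 | 2 |
| 8.00 | 7 | 2 |
| 12.0 | 4 | 2 |
| 20.0 | 3 | 2 |

(readings scatter by 1.5 percentage points)

- in percentages every species weighs as the Q in it: one G counts as two
- the numbers in the tables scatter with a standard deviation of 1.5 percentage points
- candidate steps: Q + X -> Z; X + Z -> J; X + J -> D; X + D -> L; Q + J -> G; Z -> E

* which of these holds the largest part of the Q at the end of Thursday's (D / J / Q / Z / L)
* which of these holds the largest part of the Q at the end of Wednesday's (D / J / Q / Z / L)
* final Z in Thursday's, as a percentage of the Q charged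

Read as an apparent first-order loss, the beta fall gives the decade time of Z, the time in which Z loses a factor of ten: 19.7 min. This is a reading, and its last point carries the scatter of 1.5 percentage points. Taking Thursday's Z as equal to the beta reading at 1.50 min, the time left spans 1.95 decades. Z then ends near 0.291%, less than the scatter. This reckoning therefore leaves Thursday's charge and time as written and expects no readable Z at the end.

The forecast differs. It names Z for Thursday's and L for Wednesday's, and it puts Thursday's Z at 12%, holding that “Z's decay stops when X runs out”.

Thursday's flask ends with D the largest of the listed species at 9.60%, and with Z at 0.0487%, less than the forecast's figure. Wednesday's ends with L the largest at 59.4%.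

    Q + X → Z (k = 0.0320 M⁻¹ s⁻¹)
    X + Z → J (k = 0.0370 M⁻¹ s⁻¹)
    X + J → D (k = 0.100 M⁻¹ s⁻¹)
    X + D → L (k = 0.00580 M⁻¹ s⁻¹)
    Q + J → G (k = 0.270 M⁻¹ s⁻¹)
    Z → E (k = 0.00280 s⁻¹)

At 40 min Thursday's X, the limiting reagent, stands at 0.015% of its charge. Ten times the time adds 18.3 decades by the beta reading, and Thursday's flask then shows Z at 0%. Q goes from 4.96% to 4.95%, while D stays at 9.59% and G at 57.1%. That change in Q is less than the scatter, and so is the Z still there at 40 min.

The decade count holds no X, so for the neighbour charged with 0.480 equiv of X, its Z again taken as the beta reading at 1.50 min, it gives 0.291% again. That flask holds Z at 0.0396% at 40.0 min, also less than the scatter.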